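Numbering: ring A is C6 (spiro), C7 (=C14H2), C8, C9 (OH), C10 (Br), C11 (Me2); ring B is C6, C5, C4, C3 (Me, OH), C2 (Cl), C1. With C3 read as a ketone, C3(=O)–C2–C1–C6–C7=C14 is a δ,ε-unsaturated ketone, so the C1–C6 bond is cut by an oxy-Cope transform. One anionic [3,3] shift of a fused 2-vinyloctalin-2-ol closes ring B at spiro C6, sets C6, frees the C14 methylene and leaves a C2–C3 enolate that is chlorinated at C2. The precursor carries the C6=C7 ring-fusion alkene, the C11 gem-dimethyl group and, already installed by reagent control, the C10 bromide trans to a C9 silyl ether.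

Key step: step 14

Assumption: the amine catalysts of steps 4 and 11 are taken to induce in the sense drawn (the enantiomeric catalyst is used if not); the atom labels above are kept for every intermediate.

Step 1
Reactants: 1 methyl 3,3-dimethylpent-4-enoate
Product: 3 methyl 3,3-dimethyl-4-oxobutanoate, via secondary ozonide 2 (not isolated)
Conditions: O3, CH2Cl2, −78 °C; then Me2S, −78 to 20 °C
Reagents that add atoms: ozone, [O-][O+]=O
Why: Ozonolysis with reductive work-up cleaves the only alkene to a non-enolisable aldehyde and leaves the methyl ester untouched.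

Step 2
Reactants: 3 methyl 3,3-dimethyl-4-oxobutanoate
Product: 4 methyl 3,3-dimethylpent-4-ynoate
Conditions: dimethyl (1-diazo-2-oxopropyl)phosphonate, K2CO3, MeOH, 0 to 20 °C
Reagents that add atoms: dimethyl (1-diazo-2-oxopropyl)phosphonate, CC(=O)C(=[N+]=[N-])P(=O)(OC)OC
Why: Ohira–Bestmann (Seyferth–Gilbert) homologation turns the hindered, non-enolisable aldehyde into the terminal alkyne under conditions that a methyl ester in methanol tolerates.

Step 3
Reactants: 4 methyl 3,3-dimethylpent-4-ynoate
Product: 5 3,3-dimethylpent-4-ynal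
Conditions: iBu2AlH (1.05 equiv), CH2Cl2, −78 °C; then MeOH, aq. potassium sodium tartrate
Reagents that add atoms: none
Why: Partial ester reduction with one equivalent of iBu2AlH at −78 °C should stop at the aluminium hemiacetal, which collapses to the aldehyde only on work-up.

Step 4
Reactants: 5 3,3-dimethylpent-4-ynal; 6 3-bromoprop-1-yne (propargyl bromide)
Product: 8 (5S)-5-bromo-6,6-dimethylocta-1,7-diyn-4-ol (C4 epimer mixture), via α-bromoaldehyde 7 (not isolated)
Conditions: (2R,5R)-2,5-diphenylpyrrolidine (20 mol%), PhCO2H (20 mol%), 4,4-dibromo-2,6-di-tert-butylcyclohexa-2,5-dien-1-one, CH2Cl2/pentane, −40 °C; then transfer into allenylzinc bromide (from 6 and Zn, THF, decanted from excess Zn), −78 °C; aq. NH4Cl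
Reagents that add atoms: 4,4-dibromo-2,6-di-tert-butylcyclohexa-2,5-dien-1-one, CC(C)(C)C1=CC(Br)(Br)C=C(C(C)(C)C)C1=O
Why: Enamine-catalysed α-bromination sets C10 (S) by shielding one enamine face with the C2-symmetric pyrrolidine, and the configurationally labile bromoaldehyde is trapped in the same flask by Barbier-type propargylation (SE2' addition of the allenylzinc reagent), whose carbinol selectivity is irrelevant because C9 is reset in steps 5 and 6.

Step 5
Reactants: 8 (5S)-5-bromo-6,6-dimethylocta-1,7-diyn-4-ol (C4 epimer mixture)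
Product: 9 (S)-5-bromo-6,6-dimethylocta-1,7-diyn-4-one
Conditions: Dess–Martin periodinane, CH2Cl2, 0 °C; used at once
Reagents that add atoms: none
Why: Dess–Martin oxidation converges both carbinol epimers on one ketone under near-neutral conditions, which should leave the C10 bromide unepimerised and the propargyl ketone unisomerised.

Step 6
Reactants: 9 (S)-5-bromo-6,6-dimethylocta-1,7-diyn-4-one
Product: 10 (4S,5S)-5-bromo-6,6-dimethylocta-1,7-diyn-4-ol
Conditions: NaBH4, CeCl3·7H2O, MeOH, −78 °C; AcOH quench at −78 °C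
Reagents that add atoms: none
Why: Luche-type hydride addition should follow the Cornforth (polar Felkin–Anh) model, with C–Br antiperiplanar to C=O and hydride entering anti to the bulky tertiary propargylic group, which sets C9 (S) and gives the syn bromohydrin that becomes the trans isomer once ring A is closed.

Step 7
Reactants: 10 (4S,5S)-5-bromo-6,6-dimethylocta-1,7-diyn-4-ol
Product: 11 (4S,5S)-5-bromo-4-[(tert-butyldimethylsilyl)oxy]-6,6-dimethylocta-1,7-diyne
Conditions: TBSOTf, 2,6-lutidine, CH2Cl2, −78 to 0 °C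
Reagents that add atoms: tert-butyldimethylsilyl trifluoromethanesulfonate, CC(C)(C)[Si](C)(C)OS(=O)(=O)C(F)(F)F
Why: Silyl triflate with a hindered pyridine base protects the crowded carbinol without generating an alkoxide that could displace the neighbouring bromide.

Step 8
Reactants: 11 (4S,5S)-5-bromo-4-[(tert-butyldimethylsilyl)oxy]-6,6-dimethylocta-1,7-diyne
Product: 12 tert-butyl{[(1S,2S)-2-bromo-3,3-dimethyl-4,5-dimethylidenecyclohexyl]oxy}dimethylsilane
Conditions: Pd2(dba)3·CHCl3 (2.5 mol%), P(o-tol)3 (5 mol%), AcOH, Et3SiH, benzene, 20 °C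
Reagents that add atoms: none
Why: Palladium-catalysed reductive cyclisation of the 1,7-diyne (hydropalladation, alkyne insertion, silane reduction of the dienylpalladium species) should close ring A as the 1,2-bis(methylene)cyclohexane, helped by the gem-dimethyl group, while the unactivated secondary bromide is inert to zerovalent palladium at room temperature.

Step 9
Reactants: 13 2,2-dimethyl-1,3-dioxan-5-one; 14 benzoyl chloride
Product: 15 2,2-dimethyl-4H-1,3-dioxin-5-yl benzoate
Conditions: Et3N, DMAP (cat.), CH2Cl2, 0 to 40 °C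
Reagents that add atoms: none
Why: Soft enolisation and O-acylation of the activated α,α'-dialkoxy ketone give the enol benzoate, a masked 2-acyloxyacrolein.

Step 10
Reactants: 15 2,2-dimethyl-4H-1,3-dioxin-5-yl benzoate
Product: 16 3-oxoprop-1-en-2-yl benzoate (2-benzoyloxyacrolein)
Conditions: toluene, 120 °C, sealed tube; used at once
Reagents that add atoms: none
Why: A thermal retro-hetero-Diels–Alder reaction of the 4H-1,3-dioxin expels acetone and releases the sensitive 2-acyloxyacrolein.

Step 11
Reactants: 12 tert-butyl{[(1S,2S)-2-bromo-3,3-dimethyl-4,5-dimethylidenecyclohexyl]oxy}dimethylsilane; 16 3-oxoprop-1-en-2-yl benzoate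
Product: 17 (2S,6S,7S)-6-bromo-7-[(tert-butyldimethylsilyl)oxy]-2-formyl-5,5-dimethyl-1,2,3,4,5,6,7,8-octahydronaphthalen-2-yl benzoate
Conditions: (S)-1,1'-binaphthyl-2,2'-diamine (5 mol%), Tf2NH (9.5 mol%), EtCN, −78 to −40 °C
Reagents that add atoms: none
Why: Iminium-catalysed enantioselective Diels–Alder reaction of the s-cis-locked exocyclic diene with the α-acyloxyacrolein builds the carbinol ring, the chiral diammonium salt fixing the dienophile face and thus C3 (S), while the fully substituted dienophile carbon should bond to C14 because the C5 terminus is crowded by the C11 gem-dimethyl group and the C10 bromide.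

Step 12
Reactants: 17 (2S,6S,7S)-6-bromo-7-[(tert-butyldimethylsilyl)oxy]-2-formyl-5,5-dimethyl-1,2,3,4,5,6,7,8-octahydronaphthalen-2-yl benzoate; 18 methyltriphenylphosphonium bromide
Product: 19 (2S,6S,7S)-6-bromo-7-[(tert-butyldimethylsilyl)oxy]-2-ethenyl-5,5-dimethyl-1,2,3,4,5,6,7,8-octahydronaphthalen-2-yl benzoate
Conditions: KN(SiMe3)2, THF, 0 °C; then 17, −78 to 0 °C
Reagents that add atoms: none
Why: Wittig methylenation with the small methylene ylide converts the hindered, non-enolisable aldehyde into the vinyl group (C2=C1) at low temperature, where the tertiary benzoate and the bromide are not attacked.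

Step 13
Reactants: 19 (2S,6S,7S)-6-bromo-7-[(tert-butyldimethylsilyl)oxy]-2-ethenyl-5,5-dimethyl-1,2,3,4,5,6,7,8-octahydronaphthalen-2-yl benzoate
Product: 20 (2S,6S,7S)-6-bromo-7-[(tert-butyldimethylsilyl)oxy]-2-ethenyl-5,5-dimethyl-1,2,3,4,5,6,7,8-octahydronaphthalen-2-ol
Conditions: iBu2AlH (2.5 equiv), CH2Cl2, −78 °C; aq. potassium sodium tartrate
Reagents that add atoms: none
Why: Reductive ester cleavage with iBu2AlH frees the tertiary C3 carbinol, where saponification of the hindered benzoate would be slow, and spares the silyl ether, the alkenes and the secondary bromide.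

Step 14
Reactants: 20 (2S,6S,7S)-6-bromo-7-[(tert-butyldimethylsilyl)oxy]-2-ethenyl-5,5-dimethyl-1,2,3,4,5,6,7,8-octahydronaphthalen-2-ol
Product: 22 (3S,4S,6S,10S)-4-bromo-3-[(tert-butyldimethylsilyl)oxy]-10-chloro-5,5-dimethyl-1-methylidenespiro[5.5]undecan-9-one, via potassium enolate 21 (not isolated)
Conditions: KH (1.3 equiv), 18-crown-6 (1.3 equiv), THF, 0 to 25 °C; then NCS, −78 to 0 °C; aq. NH4Cl
Reagents that add atoms: N-chlorosuccinimide, O=C1CCC(=O)N1Cl
Why: KH gives the tertiary potassium alkoxide, and with the cation sequestered by the crown ether this undergoes an anionic oxy-Cope [3,3] shift through a boat transition state (C1, C2, C3, C14, C7, C6; bicyclo[2.2.2]octane-like) in which C1 bonds to C6 as C3–C14 breaks, the charge ending as the C2–C3 enolate 21 that NCS chlorinates at C2. The closest known reaction type is the anionic oxy-Cope rearrangement of 1-vinylcyclohex-3-enols to 4-vinylcyclohexanones with electrophilic trapping of the regiodefined enolate. Ring B (C6, C1, C2, C3, C4, C5) is closed by this sigmatropic bond formation at the ring-fusion carbon, which turns the fused bicycle into the spirocycle and leaves C7=C14 exocyclic on ring A. C6 is controlled by C3: the axial vinyl group can only reach the face of C6=C7 on its own side of the bicycle, so (S)-C3 is relayed to (S)-C6; C2 is under thermodynamic control, enolisation leaving chlorine equatorial on ring B, cis to the equatorial C11 and clear of the axial C7. The step needs the [3,3] shift to beat a [1,3] shift and the bromide to survive: alkoxide acceleration and the enforced boat geometry favour the former, and the trans-diequatorial C9 silyl ether and C10 bromide offer no hydrogen antiperiplanar to bromine (C11 is quaternary), so E2 is shut off. Chlorination is confined to C2 because the enolate is formed regiospecifically and is quenched before it can equilibrate towards C4.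

Step 15
Reactants: 22 (3S,4S,6S,10S)-4-bromo-3-[(tert-butyldimethylsilyl)oxy]-10-chloro-5,5-dimethyl-1-methylidenespiro[5.5]undecan-9-one
Product: 23 (3S,4S,6S,9R,10S)-4-bromo-3-[(tert-butyldimethylsilyl)oxy]-10-chloro-5,5,9-trimethyl-1-methylidenespiro[5.5]undecan-9-ol
Conditions: MeMgBr (3 equiv), THF, −78 °C; aq. NH4Cl at −78 °C
Reagents that add atoms: methylmagnesium bromide, C[Mg]Br
Why: Grignard addition to the α-chloro ketone should occur from the equatorial direction of the locked ring B chair, as with 2-chlorocyclohexanones, placing the C3 hydroxyl axial and cis to the equatorial C2 chlorine (C3 R), and the low temperature keeps the magnesium chlorohydrinate from rearranging.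

Step 16
Reactants: 23 (3S,4S,6S,9R,10S)-4-bromo-3-[(tert-butyldimethylsilyl)oxy]-10-chloro-5,5,9-trimethyl-1-methylidenespiro[5.5]undecan-9-ol
Product: 24 (3S,4S,6S,9R,10S)-4-bromo-10-chloro-5,5,9-trimethyl-1-methylidenespiro[5.5]undecane-3,9-diol
Conditions: HF·pyridine, pyridine, THF, 0 to 20 °C
Reagents that add atoms: none
Why: Acidic fluoride removes the silyl group without forming a free alkoxide, so the trans bromohydrin cannot close to an epoxide and the tertiary chlorohydrin is untouched.

Step 17
Reactants: 24 (3S,4S,6S,9R,10S)-4-bromo-10-chloro-5,5,9-trimethyl-1-methylidenespiro[5.5]undecane-3,9-diol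
Product: 25 (4S,6S,9R,10S)-4-bromo-10-chloro-9-hydroxy-5,5,9-trimethyl-1-methylidenespiro[5.5]undecan-3-one
Conditions: Dess–Martin periodinane, pyridine, CH2Cl2, 0 °C; used at once
Reagents that add atoms: none
Why: Dess–Martin oxidation of the only secondary alcohol gives the α-bromo ketone without passing through an enolate, so C10 should not epimerise and the C7 methylene should stay out of conjugation, the tertiary alcohol being inert.

Step 18
Reactants: 25 (4S,6S,9R,10S)-4-bromo-10-chloro-9-hydroxy-5,5,9-trimethyl-1-methylidenespiro[5.5]undecan-3-one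
Product: 26 (3R,4S,6S,9R,10S)-4-bromo-10-chloro-5,5,9-trimethyl-1-methylidenespiro[5.5]undecane-3,9-diol (target CNP0121782.1)
Conditions: iBu2AlH (3 equiv), THF, −78 °C; aq. potassium sodium tartrate
Reagents that add atoms: none
Why: Carbonyl reduction with a bulky hydride: the axial methyl group on C11 blocks the axial trajectory at C9, so hydride should enter equatorially and leave the hydroxyl axial and cis to the equatorial C10 bromide (C9 R), which completes the inversion of C9 by oxidation and reduction.

Compound list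
1 | methyl 3,3-dimethylpent-4-enoate | C=CC(C)(C)CC(=O)OC | starting material
2 | methyl 3-methyl-3-(1,2,4-trioxolan-3-yl)butanoate (secondary ozonide) | COC(=O)CC(C)(C)C1OCOO1 | intermediate
3 | methyl 3,3-dimethyl-4-oxobutanoate | COC(=O)CC(C)(C)C=O | intermediate
4 | methyl 3,3-dimethylpent-4-ynoate | COC(=O)CC(C)(C)C#C | intermediate
5 | 3,3-dimethylpent-4-ynal | O=CCC(C)(C)C#C | intermediate
6 | 3-bromoprop-1-yne (propargyl bromide) | C#CCBr | starting material
7 | (S)-2-bromo-3,3-dimethylpent-4-ynal | O=C[C@@H](Br)C(C)(C)C#C | intermediate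
8 | (5S)-5-bromo-6,6-dimethylocta-1,7-diyn-4-ol, both C4 epimers | C#CCC(O)[C@@H](Br)C(C)(C)C#C | intermediate
9 | (S)-5-bromo-6,6-dimethylocta-1,7-diyn-4-one | C#CCC(=O)[C@@H](Br)C(C)(C)C#C | intermediate
10 | (4S,5S)-5-bromo-6,6-dimethylocta-1,7-diyn-4-ol (syn bromohydrin) | C#CC[C@H](O)[C@@H](Br)C(C)(C)C#C | intermediate
11 | (4S,5S)-5-bromo-4-[(tert-butyldimethylsilyl)oxy]-6,6-dimethylocta-1,7-diyne | C#CC[C@H](O[Si](C)(C)C(C)(C)C)[C@@H](Br)C(C)(C)C#C | intermediate
12 | tert-butyl{[(1S,2S)-2-bromo-3,3-dimethyl-4,5-dimethylidenecyclohexyl]oxy}dimethylsilane (ring A diene, bromide trans to silyl ether) | C=C1C[C@H](O[Si](C)(C)C(C)(C)C)[C@@H](Br)C(C)(C)C1=C | intermediate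
13 | 2,2-dimethyl-1,3-dioxan-5-one | CC1(C)OCC(=O)CO1 | starting material
14 | benzoyl chloride | O=C(Cl)c1ccccc1 | starting material
15 | 2,2-dimethyl-4H-1,3-dioxin-5-yl benzoate | CC1(C)OCC(OC(=O)c2ccccc2)=CO1 | intermediate
16 | 3-oxoprop-1-en-2-yl benzoate (2-benzoyloxyacrolein) | C=C(C=O)OC(=O)c1ccccc1 | intermediate
17 | (2S,6S,7S)-6-bromo-7-[(tert-butyldimethylsilyl)oxy]-2-formyl-5,5-dimethyl-1,2,3,4,5,6,7,8-octahydronaphthalen-2-yl benzoate (C3 S, C9 S, C10 S in target labels) | O=C[C@]1(OC(=O)c2ccccc2)CCC2=C(C1)C[C@H](O[Si](C)(C)C(C)(C)C)[C@@H](Br)C2(C)C | intermediate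
18 | methyltriphenylphosphonium bromide | C[P+](c1ccccc1)(c1ccccc1)c1ccccc1.[Br-] | starting material
19 | (2S,6S,7S)-6-bromo-7-[(tert-butyldimethylsilyl)oxy]-2-ethenyl-5,5-dimethyl-1,2,3,4,5,6,7,8-octahydronaphthalen-2-yl benzoate | C=C[C@]1(OC(=O)c2ccccc2)CCC2=C(C1)C[C@H](O[Si](C)(C)C(C)(C)C)[C@@H](Br)C2(C)C | intermediate
20 | (2S,6S,7S)-6-bromo-7-[(tert-butyldimethylsilyl)oxy]-2-ethenyl-5,5-dimethyl-1,2,3,4,5,6,7,8-octahydronaphthalen-2-ol (2-vinyloctalin-2-ol, key-step precursor) | C=C[C@]1(O)CCC2=C(C1)C[C@H](O[Si](C)(C)C(C)(C)C)[C@@H](Br)C2(C)C | intermediate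
21 | potassium (3S,4S,6S)-4-bromo-3-[(tert-butyldimethylsilyl)oxy]-5,5-dimethyl-1-methylidenespiro[5.5]undec-9-en-9-olate | C=C1C[C@H](O[Si](C)(C)C(C)(C)C)[C@@H](Br)C(C)(C)[C@]12CCC([O-])=CC2.[K+] | intermediate
22 | (3S,4S,6S,10S)-4-bromo-3-[(tert-butyldimethylsilyl)oxy]-10-chloro-5,5-dimethyl-1-methylidenespiro[5.5]undecan-9-one (key-step product) | C=C1C[C@H](O[Si](C)(C)C(C)(C)C)[C@@H](Br)C(C)(C)[C@]12CCC(=O)[C@@H](Cl)C2 | intermediate
23 | (3S,4S,6S,9R,10S)-4-bromo-3-[(tert-butyldimethylsilyl)oxy]-10-chloro-5,5,9-trimethyl-1-methylidenespiro[5.5]undecan-9-ol | C=C1C[C@H](O[Si](C)(C)C(C)(C)C)[C@@H](Br)C(C)(C)[C@]12CC[C@@](C)(O)[C@@H](Cl)C2 | intermediate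
24 | (3S,4S,6S,9R,10S)-4-bromo-10-chloro-5,5,9-trimethyl-1-methylidenespiro[5.5]undecane-3,9-diol (C9 epimer of the target) | C=C1C[C@H](O)[C@@H](Br)C(C)(C)[C@]12CC[C@@](C)(O)[C@@H](Cl)C2 | intermediate
25 | (4S,6S,9R,10S)-4-bromo-10-chloro-9-hydroxy-5,5,9-trimethyl-1-methylidenespiro[5.5]undecan-3-one | C=C1CC(=O)[C@@H](Br)C(C)(C)[C@]12CC[C@@](C)(O)[C@@H](Cl)C2 | intermediate
26 | (3R,4S,6S,9R,10S)-4-bromo-10-chloro-5,5,9-trimethyl-1-methylidenespiro[5.5]undecane-3,9-diol | C=C1C[C@@H](O)[C@@H](Br)C(C)(C)[C@]12CC[C@@](C)(O)[C@@H](Cl)C2 | target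

Total step count: 18. Longest linear sequence: 16 (steps 1 to 8 and 11 to 18; steps 9 and 10 make the dienophile).

Steps most likely to fail, riskiest first

Step 14. A [1,3] shift or a fragmentation of the alkoxide may outrun the [3,3] shift, because bond formation at C6 is slowed by the neighbouring gem-dimethyl carbon. Long exposure to the bare alkoxide may also cost hydrogen bromide if ring A leaves its diequatorial chair. The fallback works in the neutral thermal manifold, without alkoxide or enolate. It sets out from 20, which is silylated (TMSCl, imidazole, DMF) to the trimethylsilyl ether F1. Heating in degassed decalin at about 200 °C in base-washed glass should bring about the uncatalysed siloxy-Cope rearrangement to the trimethylsilyl enol ether F2, regiodefined at C2–C3. NCS in THF at 0 °C then chlorinates it at C2, and the route is rejoined at 22. Should the sigmatropic shift itself be at fault, the cycloaddition detour given for step 11 bypasses it as well.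

Step 11. The substituted dienophile carbon may bond to C5 instead of C14, or enantiofacial control may be incomplete; either gives isomers that are hard to separate from 17. The fallback makes the spiro centre directly by cycloaddition instead of by fused bicycle plus rearrangement. It sets out from 12 and returns at 23:
- Ozonolysis of the less hindered C7=C14 alkene (one equivalent of O3, pyridine, CH2Cl2, −78 °C) gives the α-methylene ketone F3.
- A Diels–Alder reaction of F3 with 2-(trimethylsilyloxy)buta-1,3-diene gives the spiro silyl enol ether F4; the catalyst is the oxazaborolidinium triflimide made from (S)-α,α-diphenylprolinol, o-tolylboronic acid and Tf2NH, and the silyloxy group fixes the regiochemistry (C3–O, C2=C3).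
- NCS gives the chloro diketone F5.
- MeMgBr at −78 °C should add only to the unhindered C3 ketone and give the hydroxy ketone F6.
- Methylenation of the hindered C7 ketone with Zn, CH2Br2 and TiCl4 returns to the route at 23.

Step 4. The α-bromo aldehyde may racemise, or the amine catalyst may be brominated before the aldehyde is consumed; either erodes the C10 configuration on which all of ring A depends. The fallback uses a stoichiometric auxiliary instead of amine catalysis. It sets out from 4 and returns at 7:
- Saponification (LiOH, THF/H2O) gives 3,3-dimethylpent-4-ynoic acid F7.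
- Acylation of lithiated (S)-4-benzyloxazolidin-2-one through the mixed pivalic anhydride gives the N-acyl oxazolidinone F8.
- The dibutylboron enolate (Bu2BOTf, iPr2NEt) is brominated with NBS on the face away from the benzyl group to give the (S)-bromo imide F9.
- LiBH4 in wet Et2O removes the auxiliary and gives the storable (S)-2-bromo-3,3-dimethylpent-4-yn-1-ol F10.
- Dess–Martin oxidation returns to the route at 7, which is propargylated at once as in step 4.

Further compounds
F1 | step 14 | {[(2S,6S,7S)-6-bromo-7-[(tert-butyldimethylsilyl)oxy]-2-ethenyl-5,5-dimethyl-1,2,3,4,5,6,7,8-octahydronaphthalen-2-yl]oxy}trimethylsilane | C=C[C@]1(O[Si](C)(C)C)CCC2=C(C1)C[C@H](O[Si](C)(C)C(C)(C)C)[C@@H](Br)C2(C)C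
F2 | step 14 | tert-butyl{[(3S,4S,6S)-4-bromo-5,5-dimethyl-1-methylidene-9-[(trimethylsilyl)oxy]spiro[5.5]undec-9-en-3-yl]oxy}dimethylsilane | C=C1C[C@H](O[Si](C)(C)C(C)(C)C)[C@@H](Br)C(C)(C)[C@]12CCC(O[Si](C)(C)C)=CC2
F3 | step 11 | (4S,5S)-4-bromo-5-[(tert-butyldimethylsilyl)oxy]-3,3-dimethyl-2-methylidenecyclohexan-1-one | C=C1C(=O)C[C@H](O[Si](C)(C)C(C)(C)C)[C@@H](Br)C1(C)C
F4 | step 11 | 4-bromo-3-[(tert-butyldimethylsilyl)oxy]-5,5-dimethyl-9-[(trimethylsilyl)oxy]spiro[5.5]undec-9-en-1-one (ring A centres and spiro centre as in 22) | O=C1C[C@H](O[Si](C)(C)C(C)(C)C)[C@@H](Br)C(C)(C)[C@]12CCC(O[Si](C)(C)C)=CC2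
F5 | step 11 | 4-bromo-3-[(tert-butyldimethylsilyl)oxy]-10-chloro-5,5-dimethylspiro[5.5]undecane-1,9-dione (stereocentres as in 22) | O=C1C[C@H](O[Si](C)(C)C(C)(C)C)[C@@H](Br)C(C)(C)[C@]12CCC(=O)[C@@H](Cl)C2
F6 | step 11 | 4-bromo-3-[(tert-butyldimethylsilyl)oxy]-10-chloro-9-hydroxy-5,5,9-trimethylspiro[5.5]undecan-1-one (stereocentres as in 23) | O=C1C[C@H](O[Si](C)(C)C(C)(C)C)[C@@H](Br)C(C)(C)[C@]12CC[C@@](C)(O)[C@@H](Cl)C2
F7 | step 4 | 3,3-dimethylpent-4-ynoic acid | OC(=O)CC(C)(C)C#C
F8 | step 4 | (S)-4-benzyl-3-(3,3-dimethylpent-4-ynoyl)oxazolidin-2-one | O=C(CC(C)(C)C#C)N1[C@@H](Cc2ccccc2)COC1=O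
F9 | step 4 | (S)-4-benzyl-3-[(S)-2-bromo-3,3-dimethylpent-4-ynoyl]oxazolidin-2-one | O=C([C@@H](Br)C(C)(C)C#C)N1[C@@H](Cc2ccccc2)COC1=O
F10 | step 4 | (S)-2-bromo-3,3-dimethylpent-4-yn-1-ol | OC[C@@H](Br)C(C)(C)C#C
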